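**Plan**
1. Retrosynthesis: first the three N-protecting groups; then the biaryl bond between imidazole C2 and C3 of the unbrominated indole, cut as a twofold C–H disconnection into imidazole 7 and N-SEM-indole 9; then the imidazole ring of 7 (its C4–C5 and N1–C2 bonds), back to an aldimine of 6-bromoindole-3-carbaldehyde and TosMIC.
2. Forward: tosylate aldehyde 1; a van Leusen annulation builds the imidazole ring as a 1,5-disubstituted unit; SEM-protect indole; an oxidative C–H/C–H coupling joins the two halves; fluoride and then acid unmask the three N–H groups.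
3. Enabling feature: the imidazole C2–H lies between N1 and N3 and is the most acidic C–H of that ring; C3–H of the indole pyrrole ring is an enamine β-carbon. Both carbons react as C–H nucleophiles, so they are joined oxidatively with no halide or boron handle on either.
4. Helpers: the N1-DMB/C5-aryl pattern left by the van Leusen step makes C2–H the only reactive azole C–H; N-tosyl silences the bromoindole; N-SEM keeps the partner indole electron-rich. All three are removed in steps 5 and 6.
5. Stereochemistry: none has to be set.

Key step: step 4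

Remark: the target has no stereocentre and no hindered biaryl axis, so it is achiral and the "single enantiomer" is simply the compound itself; the 4- and 5-substituted N–H imidazole tautomers are one compound.

**Step 1**
Reactants: 1 6-bromo-1H-indole-3-carbaldehyde
Product: 2 6-bromo-1-tosyl-1H-indole-3-carbaldehyde
Conditions: NaH, THF, 0 °C; TsCl, 0 °C → rt
Reagents that add atoms: p-toluenesulfonyl chloride (TsCl), Cc1ccc(cc1)S(=O)(=O)Cl
Why: N-sulfonylation of the sodium salt of the acidic 3-formylindole N–H is a standard protection, and the tosyl group also makes the aldehyde a better electrophile for imine formation and later deactivates this indole ring toward electrophilic palladation.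

**Step 2**
Reactants: 2 6-bromo-1-tosyl-1H-indole-3-carbaldehyde; 3 (2,4-dimethoxyphenyl)methanamine; 4 p-toluenesulfonylmethyl isocyanide (TosMIC)
Product: 7 imidazole fragment 5-(6-bromo-1-tosyl-1H-indol-3-yl)-1-(2,4-dimethoxybenzyl)-1H-imidazole, via aldimine 5 (not isolated), via 4-tosylimidazoline 6 (not isolated)
Conditions: 2 + 3, DMF, rt; then 4, K2CO3, rt → 50 °C
Reagents that add atoms: none
Why: In this van Leusen three-component imidazole synthesis the TosMIC anion adds to the imine carbon (C4–C5 bond), the imine nitrogen closes onto the isocyanide carbon (N1–C2 bond) and the 4-tosylimidazoline aromatizes by loss of p-toluenesulfinate, which should place DMB on N1 and the indolyl group on C5 and leave C2–H free; the two transient stereocentres of 6 vanish in the elimination.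

**Step 3**
Reactants: 8 1H-indole
Product: 9 1-{[2-(trimethylsilyl)ethoxy]methyl}-1H-indole
Conditions: NaH, DMF, 0 °C; SEMCl, 0 °C → rt
Reagents that add atoms: 2-(trimethylsilyl)ethoxymethyl chloride (SEMCl), C[Si](C)(C)CCOCCl
Why: N-alkylation of sodium indolide in a dipolar aprotic solvent is N-selective and gives an alkyl-type N-substituent that keeps C3 nucleophilic.

**Step 4**
Reactants: 7 imidazole fragment 5-(6-bromo-1-tosyl-1H-indol-3-yl)-1-(2,4-dimethoxybenzyl)-1H-imidazole; 9 1-{[2-(trimethylsilyl)ethoxy]methyl}-1H-indole
Product: 10 protected bis(indolyl)imidazole 5-(6-bromo-1-tosyl-1H-indol-3-yl)-1-(2,4-dimethoxybenzyl)-2-(1-{[2-(trimethylsilyl)ethoxy]methyl}-1H-indol-3-yl)-1H-imidazole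
Conditions: Pd(OAc)2 (10 mol %), CuCl (20 mol %), Cu(OAc)2·H2O (3 equiv), pyridine (1 equiv), 9 (3 equiv), 1,4-dioxane, 120 °C, N2
Reagents that add atoms: none
Why: Copper acetate-assisted deprotonation should metalate the imidazole of 7 at C2–H, the only C–H flanked by both ring nitrogens (C5 carries the bromoindolyl group and C4–H is the least acidic), and pass the imidazol-2-yl group to Pd(II), which then palladates the pyrrole ring of 9 at C3, the enamine β-carbon, before reductive elimination joins imidazole C2 to indole C3 and Cu(OAc)2 returns Pd(0) to Pd(II). The closest known reaction type is the Pd/Cu-co-catalysed oxidative C–H/C–H cross-coupling of N-alkylindoles at C3 with azoles at C2, a union of two carbon nucleophiles. No ring is closed and no stereocentre is formed, since the new biaryl axis rotates freely. The step needs cross-coupling to win over homo-coupling, which the two different metalation modes (acidity-driven for the azole, nucleophilicity-driven for the indole) and an excess of the cheap partner 9 should secure. It needs site selectivity, which rests on the 1,5-substitution of the imidazole, on the N-tosyl group that deactivates the C3-blocked bromoindole, and on the alkyl-type SEM group that keeps 9 reactive at C3. It needs the C–Br bond to survive, for which a phosphine-free Pd(II) catalyst and excess Cu(II) oxidant should keep Pd(0) short-lived.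

**Step 5**
Reactants: 10 protected bis(indolyl)imidazole
Product: 11 5-(6-bromo-1H-indol-3-yl)-1-(2,4-dimethoxybenzyl)-2-(1H-indol-3-yl)-1H-imidazole
Conditions: TBAF (1 M in THF, excess), ethylenediamine, THF, 70 °C
Reagents that add atoms: none
Why: Fluoride attack at silicon should fragment the SEM group to fluorotrimethylsilane, ethene and formaldehyde (trapped by ethylenediamine), and fluoride-mediated N-desulfonylation should cleave the electron-poor N-tosylindole in the same pot, while the N-benzylic DMB group and the aryl bromide are inert to these conditions.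

**Step 6**
Reactants: 11 5-(6-bromo-1H-indol-3-yl)-1-(2,4-dimethoxybenzyl)-2-(1H-indol-3-yl)-1H-imidazole
Product: 12 nortopsentin C
Conditions: TFA, anisole (excess), 70 °C; then aq. NaHCO3
Reagents that add atoms: none
Why: In this acidolytic N-debenzylation, protonation at N3 and SN1 loss of the stabilized 2,4-dimethoxybenzyl cation from the crowded N1 should free the imidazole, with anisole capturing the cation by Friedel–Crafts alkylation so that it does not re-alkylate the indole rings; the indole N–H groups and the C–Br bond are stable to TFA.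

**Compound list**
1 | 6-bromo-1H-indole-3-carbaldehyde | O=Cc1c[nH]c2cc(Br)ccc12 | starting material
2 | 6-bromo-1-tosyl-1H-indole-3-carbaldehyde | O=Cc1cn(S(=O)(=O)c2ccc(C)cc2)c2cc(Br)ccc12 | intermediate
3 | (2,4-dimethoxyphenyl)methanamine | COc1ccc(CN)c(OC)c1 | starting material
4 | p-toluenesulfonylmethyl isocyanide (TosMIC) | Cc1ccc(cc1)S(=O)(=O)C[N+]#[C-] | starting material
5 | (E)-N-(2,4-dimethoxybenzyl)-1-(6-bromo-1-tosyl-1H-indol-3-yl)methanimine | COc1ccc(C/N=C/c2cn(S(=O)(=O)c3ccc(C)cc3)c3cc(Br)ccc23)c(OC)c1 | intermediate (not isolated)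
6 | 5-(6-bromo-1-tosyl-1H-indol-3-yl)-1-(2,4-dimethoxybenzyl)-4-tosyl-4,5-dihydro-1H-imidazole, racemic, trans expected, one enantiomer drawn | COc1ccc(CN2C=N[C@H](S(=O)(=O)c3ccc(C)cc3)[C@H]2c2cn(S(=O)(=O)c3ccc(C)cc3)c3cc(Br)ccc23)c(OC)c1 | intermediate (not isolated)
7 | 5-(6-bromo-1-tosyl-1H-indol-3-yl)-1-(2,4-dimethoxybenzyl)-1H-imidazole | COc1ccc(Cn2cncc2-c2cn(S(=O)(=O)c3ccc(C)cc3)c3cc(Br)ccc23)c(OC)c1 | intermediate
8 | 1H-indole | c1ccc2[nH]ccc2c1 | starting material
9 | 1-{[2-(trimethylsilyl)ethoxy]methyl}-1H-indole | C[Si](C)(C)CCOCn1ccc2ccccc21 | intermediate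
10 | 5-(6-bromo-1-tosyl-1H-indol-3-yl)-1-(2,4-dimethoxybenzyl)-2-(1-{[2-(trimethylsilyl)ethoxy]methyl}-1H-indol-3-yl)-1H-imidazole | COc1ccc(Cn2c(-c3cn(COCC[Si](C)(C)C)c4ccccc34)ncc2-c2cn(S(=O)(=O)c3ccc(C)cc3)c3cc(Br)ccc23)c(OC)c1 | intermediate
11 | 5-(6-bromo-1H-indol-3-yl)-1-(2,4-dimethoxybenzyl)-2-(1H-indol-3-yl)-1H-imidazole | COc1ccc(Cn2c(-c3c[nH]c4ccccc34)ncc2-c2c[nH]c3cc(Br)ccc23)c(OC)c1 | intermediate
12 | nortopsentin C, 6-bromo-3-[2-(1H-indol-3-yl)-1H-imidazol-4-yl]-1H-indole | Brc1ccc2c(-c3c[nH]c(-c4c[nH]c5ccccc45)n3)c[nH]c2c1 | target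

**Step count:** 6 steps in total. The longest linear sequence is 5 steps (steps 1, 2, 4, 5, 6); step 3 is a one-step side branch.

**Steps most likely to fail**

Step 4. Homo-coupling of either heteroarene may outrun the cross-coupling. Transient Pd(0) may insert into the C–Br bond, leading to debromination or oligomers. The basic N3 of the imidazole may also sequester the catalyst. The fallback replaces the double C–H coupling by a redox-neutral C–H arylation with a pre-iodinated indole. It sets out from 9, which NIS in DMF at 0 °C should convert into 3-iodo-1-{[2-(trimethylsilyl)ethoxy]methyl}-1H-indole F1. Base- and ligand-free C2-selective direct arylation of 7 with F1 (Pd(OAc)2 cat., CuI, DMF, 140 °C), in which the C–I bond should react well ahead of C–Br and the N-tosyl group meets no base, returns to the route at 10.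

Step 5. Fragmentation of the SEM group at the weakly basic indole nitrogen may stop at the N-hydroxymethyl stage, and released formaldehyde may alkylate the freed indoles. The fallback uses a base-labile acyloxymethyl group instead of SEM, so that one saponification unmasks both indoles without fluoride. It sets out from 8, which NaH and chloromethyl pivalate in DMF should convert into (1H-indol-1-yl)methyl 2,2-dimethylpropanoate F2. Oxidative coupling of F2 with 7 under the conditions of step 4 should give [3-(5-(6-bromo-1-tosyl-1H-indol-3-yl)-1-(2,4-dimethoxybenzyl)-1H-imidazol-2-yl)-1H-indol-1-yl]methyl 2,2-dimethylpropanoate F3. KOH in MeOH/THF/H2O at 60 °C should then cleave the pivalate (with loss of formaldehyde) and the N-sulfonyl group and return to the route at 11.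

Step 6. Cleavage of the DMB–N bond may be incomplete, the benzyl cation may re-alkylate the free indole rings, and hot acid may oligomerize the indoles. The fallback removes DMB before any free indole exists and finishes with a single fluoride deprotection. It sets out from 7, which TFA/anisole at 70 °C should convert into 6-bromo-3-(1H-imidazol-4-yl)-1-tosyl-1H-indole F4. NaH and SEMCl in THF should protect the less hindered nitrogen to give 6-bromo-1-tosyl-3-(1-{[2-(trimethylsilyl)ethoxy]methyl}-1H-imidazol-4-yl)-1H-indole F5. Oxidative coupling of F5 with 9 under the conditions of step 4 should give 6-bromo-1-tosyl-3-[1-{[2-(trimethylsilyl)ethoxy]methyl}-2-(1-{[2-(trimethylsilyl)ethoxy]methyl}-1H-indol-3-yl)-1H-imidazol-4-yl]-1H-indole F6. TBAF/ethylenediamine in THF at 70 °C should then remove both SEM groups and the tosyl group and come back to the route at 12.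

**Further compounds**
F1 | step 4 | 3-iodo-1-{[2-(trimethylsilyl)ethoxy]methyl}-1H-indole | C[Si](C)(C)CCOCn1cc(I)c2ccccc21
F2 | step 5 | (1H-indol-1-yl)methyl 2,2-dimethylpropanoate | CC(C)(C)C(=O)OCn1ccc2ccccc21
F3 | step 5 | [3-(5-(6-bromo-1-tosyl-1H-indol-3-yl)-1-(2,4-dimethoxybenzyl)-1H-imidazol-2-yl)-1H-indol-1-yl]methyl 2,2-dimethylpropanoate | COc1ccc(Cn2c(-c3cn(COC(=O)C(C)(C)C)c4ccccc34)ncc2-c2cn(S(=O)(=O)c3ccc(C)cc3)c3cc(Br)ccc23)c(OC)c1
F4 | step 6 | 6-bromo-3-(1H-imidazol-4-yl)-1-tosyl-1H-indole | Brc1ccc2c(-c3c[nH]cn3)cn(S(=O)(=O)c3ccc(C)cc3)c2c1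
F5 | step 6 | 6-bromo-1-tosyl-3-(1-{[2-(trimethylsilyl)ethoxy]methyl}-1H-imidazol-4-yl)-1H-indole | Brc1ccc2c(-c3cn(COCC[Si](C)(C)C)cn3)cn(S(=O)(=O)c3ccc(C)cc3)c2c1
F6 | step 6 | 6-bromo-1-tosyl-3-[1-{[2-(trimethylsilyl)ethoxy]methyl}-2-(1-{[2-(trimethylsilyl)ethoxy]methyl}-1H-indol-3-yl)-1H-imidazol-4-yl]-1H-indole | Brc1ccc2c(-c3cn(COCC[Si](C)(C)C)c(-c4cn(COCC[Si](C)(C)C)c5ccccc45)n3)cn(S(=O)(=O)c3ccc(C)cc3)c2c1
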